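**Retrosynthetic overview**

1. The last bond cut is the O–CH3 bond on C6' of ring B (the oxygen between the C5' methyl and the C1' bridge, para to the C3' propanoyl). This leads back to symmetric hexaol 10, whose two para hydroxyls are equivalent.
2. Key disconnection: both aryl–C(=O) bonds together (C1 of ring A, C3' of ring B). Each propanoyl group sits on the one ring carbon that lies between two oxygen-bearing carbons and stays unsubstituted once the methyl group and the CH2 bridge are in place. A two-directional Friedel–Crafts propanoylation of the hexa-O-benzyl diarylmethane 6 with two molecules of propanoic acid is therefore fixed in its regiochemistry.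
3. The CH2 bridge is cut to formaldehyde and two molecules of 2,4,6-tris(benzyloxy)toluene 3, which comes from 2-methylphloroglucinol 1 through its triacetate 2.
4. No ring is formed at any stage; both benzene rings come intact from 1, and the target has no stereocentre.

Key step: step 4

Assumption: as in monomeric acylphloroglucinols, the hydroxyl para to the acyl group is taken to be the most acidic one and the first to react with diazomethane.

**Route**

Step 1
Reactants: 1 2-methylbenzene-1,3,5-triol (2-methylphloroglucinol)
Product: 2 2-methylbenzene-1,3,5-triyl triacetate
Conditions: Ac2O (4 equiv), pyridine, DMAP (cat.), 0 °C → rt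
Reagents that add atoms: acetic anhydride, CC(=O)OC(C)=O
Why: Exhaustive O-acetylation of the three phenols (nucleophilic acyl substitution) should give the triacetate, which masks the electron-rich ring so that the benzylation of step 2 is not diverted to ring carbon.

Step 2
Reactants: 2 2-methylbenzene-1,3,5-triyl triacetate
Product: 3 1,3,5-tris(benzyloxy)-2-methylbenzene
Conditions: NaH (6.5 equiv), BnCl (3.6 equiv), DMF, 0 °C; H2O (3.0 equiv, slow addition); rt
Reagents that add atoms: benzyl chloride, ClCc1ccccc1
Why: One-pot deacetylation and Williamson ether synthesis, in which hydroxide from NaH and the metered water unmasks one phenoxide at a time for immediate O-benzylation while the remaining acetoxy groups keep the ring too electron-poor for the C-benzylation typical of free phloroglucinol anions.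

Step 3
Reactants: 3 1,3,5-tris(benzyloxy)-2-methylbenzene (two molecules are incorporated; 3.3 equiv per formaldehyde, excess recovered); 4 formaldehyde (used as paraformaldehyde)
Product: 6 bis[2,4,6-tris(benzyloxy)-3-methylphenyl]methane, via benzylic alcohol 5 (not isolated)
Conditions: (CH2O)n (0.3 equiv), TsOH·H2O (10 mol %), AcOH–CH2Cl2, rt → 40 °C
Reagents that add atoms: none
Why: Acid-catalysed hydroxymethylation followed by Friedel–Crafts benzylation (the bis(aryl)methane condensation known for 1,3,5-trialkoxybenzenes and formaldehyde), in which protonated formaldehyde attacks one of the two equivalent free ring carbons of 3, alcohol 5 ionises to a trialkoxybenzyl cation that a second molecule of 3 traps, and the excess of arene should keep the more crowded product from being bridged further.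

Step 4
Reactants: 6 bis[2,4,6-tris(benzyloxy)-3-methylphenyl]methane; 7 propanoic acid (two molecules are incorporated, one per ring; 6 equiv used)
Product: 9 bis[2,4,6-tris(benzyloxy)-3-methyl-5-propanoylphenyl]methane, via mono-propanoyl diarylmethane 8 (not isolated)
Conditions: EtCO2H (6 equiv), (CF3CO)2O (6 equiv), CH2Cl2, 0 °C → rt
Reagents that add atoms: propanoic acid (second molecule of 7), CCC(=O)O
Why: Propanoic acid and trifluoroacetic anhydride form propanoic trifluoroacetic anhydride, a propanoyl-cation donor that needs no Lewis acid; one molecule attacks the single unsubstituted carbon of one ring of 6, which lies between two benzyloxy-bearing carbons and para to the third, and loss of the proton from the arenium ion gives mono-ketone 8. The second ring is insulated from the new carbonyl by the CH2 bridge, keeps its full nucleophilicity and is acylated in the same way by a second molecule of the mixed anhydride to give 9, so the two C(aryl)–C(=O) bonds (C1 of ring A and C3' of ring B of the target) are made in one operation that consumes two molecules of propanoic acid. The closest known reaction type is the trifluoroacetic anhydride-mediated Friedel–Crafts acylation of 1,3,5-trialkoxybenzenes with free carboxylic acids. No ring is closed and no stereocentre is formed. The step needs site selectivity (C–H substitution rather than ipso attack at the bridge-bearing carbon, which would cut the diarylmethane) and chemoselectivity (acylation before acidolysis of the benzyl ethers); the substrate secures the first because each ring offers exactly one free and least hindered position, and the mild Lewis-acid-free medium together with the high nucleophilicity of that position should secure the second, while each ring is deactivated towards further attack once its ketone is in place.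

Step 5
Reactants: 9 bis[2,4,6-tris(benzyloxy)-3-methyl-5-propanoylphenyl]methane
Product: 10 bis(2,4,6-trihydroxy-3-methyl-5-propanoylphenyl)methane
Conditions: H2 (1 atm), 10% Pd/C, EtOAc–MeOH, rt
Reagents that add atoms: none
Why: Heterogeneous hydrogenolysis of the six benzyl aryl ethers should free the hexaol, because the aryl ketones become chelated di-ortho-hydroxy carbonyls of vinylogous-acid character that are not reduced at balloon pressure and the diarylmethane C–C bonds are inert.

Step 6
Reactants: 10 bis(2,4,6-trihydroxy-3-methyl-5-propanoylphenyl)methane
Product: 11 1-[3-[(2,4-dihydroxy-6-methoxy-5-methyl-3-propanoylphenyl)methyl]-2,4,6-trihydroxy-5-methylphenyl]propan-1-one (target)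
Conditions: CH2N2 (0.9 equiv, titrated Et2O solution), Et2O–MeOH, −20 → 0 °C; unreacted 10 recovered
Reagents that add atoms: diazomethane, C=[N+]=[N-]
Why: O-Methylation of a phenol with diazomethane, in which the hydroxyl para to a propanoyl group (between the ring methyl and the bridge) is the most acidic and is not chelated to the carbonyl, so it should protonate diazomethane first and be methylated within the ion pair; the two para hydroxyls are symmetry-equivalent, so either gives 11, and a slight deficit of reagent should hold the reaction at the mono-ether.

**Compound list**

1 | 2-methylbenzene-1,3,5-triol | Cc1c(O)cc(O)cc1O | starting material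
2 | 2-methylbenzene-1,3,5-triyl triacetate | Cc1c(OC(C)=O)cc(OC(C)=O)cc1OC(C)=O | intermediate
3 | 1,3,5-tris(benzyloxy)-2-methylbenzene | Cc1c(OCc2ccccc2)cc(OCc2ccccc2)cc1OCc1ccccc1 | intermediate
4 | formaldehyde (as paraformaldehyde) | C=O | starting material
5 | [2,4,6-tris(benzyloxy)-3-methylphenyl]methanol | Cc1c(OCc2ccccc2)cc(OCc2ccccc2)c(CO)c1OCc1ccccc1 | intermediate
6 | bis[2,4,6-tris(benzyloxy)-3-methylphenyl]methane | Cc1c(OCc2ccccc2)cc(OCc2ccccc2)c(Cc2c(OCc3ccccc3)cc(OCc3ccccc3)c(C)c2OCc2ccccc2)c1OCc1ccccc1 | intermediate
7 | propanoic acid | CCC(=O)O | starting material
8 | 1-[2,4,6-tris(benzyloxy)-3-methyl-5-[[2,4,6-tris(benzyloxy)-3-methylphenyl]methyl]phenyl]propan-1-one | CCC(=O)c1c(OCc2ccccc2)c(C)c(OCc2ccccc2)c(Cc2c(OCc3ccccc3)cc(OCc3ccccc3)c(C)c2OCc2ccccc2)c1OCc1ccccc1 | intermediate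
9 | bis[2,4,6-tris(benzyloxy)-3-methyl-5-propanoylphenyl]methane | CCC(=O)c1c(OCc2ccccc2)c(C)c(OCc2ccccc2)c(Cc2c(OCc3ccccc3)c(C(=O)CC)c(OCc3ccccc3)c(C)c2OCc2ccccc2)c1OCc1ccccc1 | intermediate
10 | bis(2,4,6-trihydroxy-3-methyl-5-propanoylphenyl)methane | CCC(=O)c1c(O)c(C)c(O)c(Cc2c(O)c(C(=O)CC)c(O)c(C)c2O)c1O | intermediate
11 | 1-[3-[(2,4-dihydroxy-6-methoxy-5-methyl-3-propanoylphenyl)methyl]-2,4,6-trihydroxy-5-methylphenyl]propan-1-one | CCC(=O)c1c(O)c(C)c(O)c(Cc2c(O)c(C(=O)CC)c(O)c(C)c2OC)c1O | target

**Step count**

Total steps: 6. Longest linear sequence: 6 steps (1 → 2 → 3 → 6 → 9 → 10 → 11).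

**Steps most likely to fail**

Step 4 (key step). The trifluoroacetic acid released in the mixed-anhydride medium may cleave benzyl ethers before both rings are acylated, with O-acylation of the freed phenols. The acylating species may also attack ipso at the bridge-bearing carbon and expel the stabilised benzylic cation, which cuts the diarylmethane. The fallback avoids acid altogether and sets out from 6. Electrophilic bromination with N-bromosuccinimide (2.1 equiv, CH2Cl2, 0 °C, dark) at the same two free ring carbons should give the dibromide bis[2,4,6-tris(benzyloxy)-3-bromo-5-methylphenyl]methane F1. Double bromine–lithium exchange (n-BuLi, THF, −78 °C) followed by N-methoxy-N-methylpropanamide should then give the diketone, and the route is rejoined at 9.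

Step 6. The single methylation is spread statistically over the two equivalent para hydroxyls of different molecules, so unmethylated, mono- and di-methylated dimers form together and must be separated and recycled. Over-methylation at a non-chelated ortho hydroxyl can add to this. The fallback differentiates the two rings before they are joined; it sets out from 1 and 7, gives up the late double acylation, and is held in reserve only.
- Friedel–Crafts acylation of 1 with 7 (BF3·OEt2, 80 °C) should give 1-(2,4,6-trihydroxy-3-methylphenyl)propan-1-one F2.
- Part of F2 is methylated with diazomethane (1 equiv, Et2O–MeOH, 0 °C) at its only para hydroxyl to give 1-(2,6-dihydroxy-4-methoxy-3-methylphenyl)propan-1-one F3.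
- Aminomethylation of F3 at its single free ring carbon with N,N-dimethylmethyleneiminium iodide (CH2=NMe2+ I−, Eschenmoser's salt; CH2Cl2–MeCN, rt) should give the Mannich base 1-[3-[(dimethylamino)methyl]-2,6-dihydroxy-4-methoxy-5-methylphenyl]propan-1-one F4.
- Heating F4 with F2 (1.5 equiv) in 1,4-dioxane at 90 °C should expel dimethylamine through an ortho-quinone methide, which F2 traps at its only free ring carbon. The route is rejoined at the target 11.

Step 3. The diarylmethane still carries one free carbon on each ring, and free formaldehyde, released from paraformaldehyde at an ill-defined rate, may bridge it further to tri- and higher arylmethanes that are hard to remove. The fallback uses a single, isolated electrophile and sets out from 3. Vilsmeier–Haack formylation (POCl3, DMF, 0 °C → rt; aqueous NaOAc) should give 2,4,6-tris(benzyloxy)-3-methylbenzaldehyde F5. Reduction with NaBH4 (MeOH–THF, 0 °C) gives benzylic alcohol 5, now isolated. Slow addition of 5 to 3 (3 equiv) with TsOH·H2O (5 mol %) in CH2Cl2 at rt should give the Friedel–Crafts benzylation product, and the route is rejoined at 6.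

**Further compounds**

F1 | step 4 | bis[2,4,6-tris(benzyloxy)-3-bromo-5-methylphenyl]methane | Cc1c(OCc2ccccc2)c(Br)c(OCc2ccccc2)c(Cc2c(OCc3ccccc3)c(Br)c(OCc3ccccc3)c(C)c2OCc2ccccc2)c1OCc1ccccc1
F2 | step 6 | 1-(2,4,6-trihydroxy-3-methylphenyl)propan-1-one | CCC(=O)c1c(O)cc(O)c(C)c1O
F3 | step 6 | 1-(2,6-dihydroxy-4-methoxy-3-methylphenyl)propan-1-one | CCC(=O)c1c(O)cc(OC)c(C)c1O
F4 | step 6 | 1-[3-[(dimethylamino)methyl]-2,6-dihydroxy-4-methoxy-5-methylphenyl]propan-1-one | CCC(=O)c1c(O)c(CN(C)C)c(OC)c(C)c1O
F5 | step 3 | 2,4,6-tris(benzyloxy)-3-methylbenzaldehyde | Cc1c(OCc2ccccc2)cc(OCc2ccccc2)c(C=O)c1OCc1ccccc1
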